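**Plan**
- Retrosynthesis cuts, in this order: the two N2–CH2 bonds to the butane-1,4-diyl bridge and the two C5–Cl bonds; each C3–C9 bond to the dienyl chain; C3–C4 and C4a–C8a of the core; finally C8–C7 and C6–C5 of the open chain.
- Enabling feature: the hetero-ring (N2, C1, C3, C4, C4a, C8a) shares the C4a–C8a edge with the carbocycle (C4a, C5, C6, C7, C8, C8a). N2, C1, C3 and C8a can therefore come from a 1,2,4-triazine, and C4a/C4 from a terminal alkyne at the end of its 6-acyl chain C8–C7–C6–C5.
- Forward: the chain is built on the triazine ester (enolate acylation, thioester to aldehyde, propargylation, oxidation); one thermal cycloaddition with loss of N2 then closes the carbocycle and the pyridine together; O-silylation, C3 coupling with the dienylboronic acid, double N-alkylation and C5 chlorination finish the route.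
- Stereochemistry: C7 comes from (R)-lactic acid by self-regeneration of stereocentres (acylation trans to the tert-butyl group of the cis-dioxolanone). The side-chain centre comes from (S)-2-methylbutan-1-ol. The two E-alkenes come from a stabilised Wittig reaction and a syn-hydroboration.

Key step: step 8

Assumption: the product of the key step is drawn as its 5H-6,8-dione tautomer; it may rest as the 2H (N–H) or 6-enol form, all of which should give the same silyl enol ether in step 9, and the homopropargylic alcohol of step 6 is carried as both carbinol epimers because that centre becomes a ketone in step 7.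

**Route**

Step 1
Reactants: 1 ethyl 5-chloro-3-(methylsulfanyl)-1,2,4-triazine-6-carboxylate
Product: 2 ethyl 3-(methylsulfanyl)-1,2,4-triazine-6-carboxylate
Conditions: Pd(PPh3)4 (5 mol %), Bu3SnH (1.1 equiv), toluene, 25 → 50 °C
Reagents that add atoms: none
Why: Palladium-catalysed hydrodehalogenation should work because the imidoyl-type C5–Cl bond adds to Pd(0) far faster than the C–S bond (which needs a copper cofactor), and the tin hydride then supplies the hydrogen that later becomes C1–H of the pyridine.

Step 2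
Reactants: 3 (R)-lactic acid; 4 pivalaldehyde
Product: 5 (2R,5R)-2-tert-butyl-5-methyl-1,3-dioxolan-4-one
Conditions: TsOH·H2O (cat.), H2SO4 (cat.), pentane, reflux, Dean–Stark; cis isomer crystallised from Et2O/pentane, −78 °C
Reagents that add atoms: none
Why: Acid-catalysed acetalisation under thermodynamic control should favour the cis-dioxolanone, which stores the lactate configuration in the new acetal centre (first half of self-regeneration of stereocentres).

Step 3
Reactants: 5 (2R,5R)-2-tert-butyl-5-methyl-1,3-dioxolan-4-one; 2 ethyl 3-(methylsulfanyl)-1,2,4-triazine-6-carboxylate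
Product: 7 (2R,5S)-2-tert-butyl-5-methyl-5-{[3-(methylsulfanyl)-1,2,4-triazin-6-yl]carbonyl}-1,3-dioxolan-4-one, via lithium dioxolanone enolate 6 (not isolated)
Conditions: LDA (commercial solution, 1.05 equiv), THF, −78 °C; then 2 (1.1 equiv), −78 °C; AcOH quench at −78 °C
Reagents that add atoms: none
Why: Crossed Claisen acylation of a lithium ester enolate by a non-enolisable, electron-poor heteroaryl ester should form the C8–C7 bond; the tert-butyl group shields one face of the planar enolate, so the acyl group enters trans to it and the quaternary centre (C7 of the target) is set with overall retention of the lactate configuration.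

Step 4
Reactants: 7 (2R,5S)-2-tert-butyl-5-methyl-5-{[3-(methylsulfanyl)-1,2,4-triazin-6-yl]carbonyl}-1,3-dioxolan-4-one
Product: 9 S-methyl (2S)-2-(acetyloxy)-2-methyl-3-[3-(methylsulfanyl)-1,2,4-triazin-6-yl]-3-oxopropanethioate, via sodium alkoxide 8 (not isolated)
Conditions: NaSMe (1.0 equiv), THF/DMF, −40 °C; then Ac2O (2 equiv), DMAP (cat.), −40 → 0 °C
Reagents that add atoms: sodium methanethiolate, [Na+].[S-]C; acetic anhydride, CC(=O)OC(C)=O
Why: Acyl substitution by thiolate at the activated acylal-type lactone carbonyl should release pivalaldehyde and a tertiary alkoxide that is O-acetylated in the same flask; methanethiolate is chosen because any SNAr exchange at the triazine C3–SMe group is degenerate, and the stereocentre is not touched.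

Step 5
Reactants: 9 S-methyl (2S)-2-(acetyloxy)-2-methyl-3-[3-(methylsulfanyl)-1,2,4-triazin-6-yl]-3-oxopropanethioate
Product: 10 (2R)-2-methyl-1-[3-(methylsulfanyl)-1,2,4-triazin-6-yl]-1,3-dioxopropan-2-yl acetate
Conditions: Et3SiH (3 equiv), 10% Pd/C, acetone, 25 °C
Reagents that add atoms: none
Why: Fukuyama reduction should convert the thioester into the aldehyde while leaving the ketone, the acetate and the heteroaryl thioether alone, a chemoselectivity that a hydride reagent could not give.

Step 6
Reactants: 10 (2R)-2-methyl-1-[3-(methylsulfanyl)-1,2,4-triazin-6-yl]-1,3-dioxopropan-2-yl acetate; 11 allenylboronic acid pinacol ester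
Product: 13 (2R,3RS)-3-hydroxy-2-methyl-1-[3-(methylsulfanyl)-1,2,4-triazin-6-yl]-1-oxohex-5-yn-2-yl acetate, via pinacol borate ester 12 (not isolated)
Conditions: 11 (1.5 equiv), (PhO)2P(O)OH (10 mol %), toluene, 0 → 25 °C; aqueous work-up
Reagents that add atoms: none
Why: Brønsted-acid-catalysed propargylation of an aldehyde by an allenylboronate through a cyclic SE2′ transition state should give only the homopropargylic alcohol (C6–C5 bond) and spare the hindered ketone; the configuration of the new carbinol centre is irrelevant because it is oxidised in step 7.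

Step 7
Reactants: 13 (2R,3RS)-3-hydroxy-2-methyl-1-[3-(methylsulfanyl)-1,2,4-triazin-6-yl]-1-oxohex-5-yn-2-yl acetate
Product: 14 (2R)-2-methyl-1-[3-(methylsulfanyl)-1,2,4-triazin-6-yl]-1,3-dioxohex-5-yn-2-yl acetate
Conditions: Dess–Martin periodinane (1.3 equiv), CH2Cl2, 0 → 25 °C; filtration through neutral silica, used at once
Reagents that add atoms: none
Why: Dess–Martin oxidation runs under neutral to weakly acidic conditions, so the β,γ-alkynyl ketone should form without base-induced isomerisation to the allenyl ketone and without acetyl migration.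

Step 8
Reactants: 14 (2R)-2-methyl-1-[3-(methylsulfanyl)-1,2,4-triazin-6-yl]-1,3-dioxohex-5-yn-2-yl acetate
Product: 16 (7R)-7-methyl-3-(methylsulfanyl)-6,8-dioxo-5,6,7,8-tetrahydroisoquinolin-7-yl acetate, via bridged dinitrogen cycloadduct 15 (not isolated)
Conditions: PhCl (0.01 M), 130 °C, Ar, base-free glassware
Reagents that add atoms: none
Why: The electron-poor triazine, whose LUMO is lowered further by the 6-acyl group, should react as an azadiene across C3 and C6 with the tethered terminal alkyne in an intramolecular inverse-electron-demand Diels–Alder reaction, and the bridged adduct 15 then loses dinitrogen by retro-Diels–Alder reaction to give the aromatic pyridine. The closest known reaction type is the thermal intramolecular cycloaddition of 1,2,4-triazines to tethered alkynes with loss of N2, which gives ring-fused pyridines. The carbocycle closes as the C4a–C8a bond forms: the four-atom tether C8–C7–C6–C5 folds the alkyne over the triazine face so that a six-membered ring results, helped by the gem-disubstituted C7. The pyridine ring closes in the same [4+2] event through the C3–C4 and C4a–C8a bonds and becomes aromatic on cycloreversion. No stereocentre is created, and the quaternary C7 carries no hydrogen and so cannot epimerise. The regioselectivity needed is secured by the tether, which can only deliver the internal alkyne carbon to triazine C6 and the terminal carbon to C3, and the chemoselectivity over alkyne-to-allene isomerisation is secured by base-free thermal conditions at high dilution.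

Step 9
Reactants: 16 (7R)-7-methyl-3-(methylsulfanyl)-6,8-dioxo-5,6,7,8-tetrahydroisoquinolin-7-yl acetate
Product: 17 (7R)-6-[(tert-butyldimethylsilyl)oxy]-7-methyl-3-(methylsulfanyl)-8-oxo-7,8-dihydroisoquinolin-7-yl acetate
Conditions: TBSOTf (1.2 equiv), Et3N (2 equiv), CH2Cl2, −78 → 0 °C
Reagents that add atoms: tert-butyldimethylsilyl triflate, CC(C)(C)[Si](C)(C)OS(=O)(=O)C(F)(F)F
Why: Soft enolisation and O-silylation at the only enolisable position (C5) should give the silyl enol ether, which fixes the hetero-ring as a true pyridine so that the thioether stays electron-poor for coupling and the ring nitrogen is the only nucleophilic site in the later alkylation.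

Step 10
Reactants: 18 (S)-2-methylbutan-1-ol
Product: 19 (S)-2-methylbutanal
Conditions: TEMPO (1 mol %), KBr (10 mol %), NaOCl (1.1 equiv), CH2Cl2/H2O, pH 9, 0 °C
Reagents that add atoms: none
Why: TEMPO/bleach oxidation under buffered biphasic conditions should deliver the α-branched aldehyde fast enough to avoid enolisation, so the (S) centre is kept.

Step 11
Reactants: 19 (S)-2-methylbutanal; 20 2-(triphenyl-λ5-phosphanylidene)propanal
Product: 21 (2E,4S)-2,4-dimethylhex-2-enal
Conditions: toluene, 80 °C (sealed vessel)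
Reagents that add atoms: none
Why: Wittig reaction with a formyl-stabilised ylide should give the E-trisubstituted enal under thermodynamic control, and the ylide is too weakly basic to epimerise the α-centre.

Step 12
Reactants: 21 (2E,4S)-2,4-dimethylhex-2-enal
Product: 22 (3E,5S)-3,5-dimethylhept-3-en-1-yne
Conditions: TMSCHN2 (1.2 equiv), n-BuLi (1.2 equiv), THF, −78 → 0 °C
Reagents that add atoms: (trimethylsilyl)diazomethane, C[Si](C)(C)C=[N+]=[N-]
Why: Colvin homologation (addition of lithiated TMS-diazomethane, Peterson elimination and 1,2-hydride shift of the alkylidene carbene) should turn the aldehyde into the terminal alkyne at low temperature without conjugate addition or loss of alkene geometry.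

Step 13
Reactants: 22 (3E,5S)-3,5-dimethylhept-3-en-1-yne
Product: 24 [(1E,3E,5S)-3,5-dimethylhepta-1,3-dien-1-yl]boronic acid, via catechol boronate 23 (not isolated)
Conditions: catecholborane (1.1 equiv), THF, 65 °C; then H2O, 25 °C
Reagents that add atoms: catecholborane, B1Oc2ccccc2O1; water, O
Why: Hydroboration of the terminal alkyne is syn and anti-Markovnikov and ignores the trisubstituted alkene, so hydrolysis should give the (1E,3E)-dienylboronic acid.

Step 14
Reactants: 17 (7R)-6-[(tert-butyldimethylsilyl)oxy]-7-methyl-3-(methylsulfanyl)-8-oxo-7,8-dihydroisoquinolin-7-yl acetate; 24 [(1E,3E,5S)-3,5-dimethylhepta-1,3-dien-1-yl]boronic acid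
Product: 25 (7R)-6-[(tert-butyldimethylsilyl)oxy]-3-[(1E,3E,5S)-3,5-dimethylhepta-1,3-dien-1-yl]-7-methyl-8-oxo-7,8-dihydroisoquinolin-7-yl acetate
Conditions: Pd2(dba)3 (2.5 mol %), tri(2-furyl)phosphine (10 mol %), CuTC (1.5 equiv), THF, 50 °C
Reagents that add atoms: none
Why: Liebeskind–Srogl coupling of a 2-(methylsulfanyl)pyridine, activated by the acyl group para to the C–S carbon, with an alkenylboronic acid under base-free conditions should form the C3–C9 bond with retention of alkene geometry and tolerate acetate, ketone and silyl enol ether.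

Step 15
Reactants: 25 (7R)-6-[(tert-butyldimethylsilyl)oxy]-3-[(1E,3E,5S)-3,5-dimethylhepta-1,3-dien-1-yl]-7-methyl-8-oxo-7,8-dihydroisoquinolin-7-yl acetate (2 equiv); 26 1,4-diiodobutane
Product: 28 (7R,7'R)-2,2'-(butane-1,4-diyl)bis{3-[(1E,3E,5S)-3,5-dimethylhepta-1,3-dien-1-yl]-7-methyl-6,8-dioxo-2,6,7,8-tetrahydroisoquinolin-7-yl} diacetate, via bis-pyridinium diiodide 27 (not isolated)
Conditions: 26 (0.48 equiv), MeCN, 75 °C; then CsF (1.1 equiv per silyl group), 25 °C
Reagents that add atoms: none
Why: Menshutkin N-alkylation of the pyridine nitrogen at both ends of the diiodide, followed by fluoride-induced loss of the silyl group from each 6-silyloxy pyridinium (the logic of silyl-mediated N-alkylation of pyridones), should give the neutral N-alkyl vinylogous 4-pyridone in both halves without competing O-alkylation.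

Step 16
Reactants: 28 (7R,7'R)-2,2'-(butane-1,4-diyl)bis{3-[(1E,3E,5S)-3,5-dimethylhepta-1,3-dien-1-yl]-7-methyl-6,8-dioxo-2,6,7,8-tetrahydroisoquinolin-7-yl} diacetate
Product: 29 penazaphilone I
Conditions: NCS (2.05 equiv), MeCN, 0 → 25 °C
Reagents that add atoms: N-chlorosuccinimide, O=C1CCC(=O)N1Cl
Why: Electrophilic chlorination of the enaminone should occur at C5 in each half, because C5 is the nucleophilic terminus of the N2–C3=C4–C4a=C5 push–pull system and attack there gives a pyridinium-stabilised cation, which the dienyl chain cannot match.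

**Compound list**

1 | ethyl 5-chloro-3-(methylsulfanyl)-1,2,4-triazine-6-carboxylate | CCOC(=O)c1nnc(SC)nc1Cl | starting material
2 | ethyl 3-(methylsulfanyl)-1,2,4-triazine-6-carboxylate | CCOC(=O)c1cnc(SC)nn1 | intermediate
3 | (R)-lactic acid | C[C@@H](O)C(=O)O | starting material
4 | pivalaldehyde | CC(C)(C)C=O | starting material
5 | (2R,5R)-2-tert-butyl-5-methyl-1,3-dioxolan-4-one (cis) | C[C@H]1O[C@@H](C(C)(C)C)OC1=O | intermediate
6 | lithium (2R)-2-tert-butyl-5-methyl-1,3-dioxol-4-olate (enolate of 5) | [Li+].CC1=C([O-])O[C@H](C(C)(C)C)O1 | intermediate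
7 | (2R,5S)-2-tert-butyl-5-methyl-5-{[3-(methylsulfanyl)-1,2,4-triazin-6-yl]carbonyl}-1,3-dioxolan-4-one | C[C@@]1(C(=O)c2cnc(SC)nn2)O[C@@H](C(C)(C)C)OC1=O | intermediate
8 | sodium (2S)-2-methyl-1-(methylsulfanyl)-3-[3-(methylsulfanyl)-1,2,4-triazin-6-yl]-1,3-dioxopropan-2-olate | [Na+].CSc1ncc(nn1)C(=O)[C@](C)([O-])C(=O)SC | intermediate
9 | S-methyl (2S)-2-(acetyloxy)-2-methyl-3-[3-(methylsulfanyl)-1,2,4-triazin-6-yl]-3-oxopropanethioate | CSc1ncc(nn1)C(=O)[C@](C)(OC(C)=O)C(=O)SC | intermediate
10 | (2R)-2-methyl-1-[3-(methylsulfanyl)-1,2,4-triazin-6-yl]-1,3-dioxopropan-2-yl acetate | CSc1ncc(nn1)C(=O)[C@](C)(OC(C)=O)C=O | intermediate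
11 | allenylboronic acid pinacol ester | C=C=CB1OC(C)(C)C(C)(C)O1 | starting material
12 | pinacol borate ester of alcohol 13 (both carbinol epimers) | CSc1ncc(nn1)C(=O)[C@](C)(OC(C)=O)C(CC#C)OB1OC(C)(C)C(C)(C)O1 | intermediate
13 | (2R,3RS)-3-hydroxy-2-methyl-1-[3-(methylsulfanyl)-1,2,4-triazin-6-yl]-1-oxohex-5-yn-2-yl acetate | CSc1ncc(nn1)C(=O)[C@](C)(OC(C)=O)C(O)CC#C | intermediate
14 | (2R)-2-methyl-1-[3-(methylsulfanyl)-1,2,4-triazin-6-yl]-1,3-dioxohex-5-yn-2-yl acetate | CSc1ncc(nn1)C(=O)[C@](C)(OC(C)=O)C(=O)CC#C | intermediate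
15 | bridged cycloadduct: 4-(methylsulfanyl)-2,3,5-triazabicyclo[2.2.2]octa-2,5,7-triene whose C1 and C7 are spanned by –C(=O)–C(Me)(OAc)–C(=O)–CH2– (first carbonyl on C1; both bridgehead diastereomers) | CSC12N=NC(C=N1)(C(=O)[C@](C)(OC(C)=O)C(=O)C3)C3=C2 | intermediate
16 | (7R)-7-methyl-3-(methylsulfanyl)-6,8-dioxo-5,6,7,8-tetrahydroisoquinolin-7-yl acetate | CSc1cc2CC(=O)[C@@](C)(OC(C)=O)C(=O)c2cn1 | intermediate
17 | (7R)-6-[(tert-butyldimethylsilyl)oxy]-7-methyl-3-(methylsulfanyl)-8-oxo-7,8-dihydroisoquinolin-7-yl acetate | CSc1cc2C=C(O[Si](C)(C)C(C)(C)C)[C@@](C)(OC(C)=O)C(=O)c2cn1 | intermediate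
18 | (S)-2-methylbutan-1-ol | CC[C@H](C)CO | starting material
19 | (S)-2-methylbutanal | CC[C@H](C)C=O | intermediate
20 | 2-(triphenyl-λ5-phosphanylidene)propanal | CC(C=O)=P(c1ccccc1)(c1ccccc1)c1ccccc1 | starting material
21 | (2E,4S)-2,4-dimethylhex-2-enal | CC[C@H](C)/C=C(C)/C=O | intermediate
22 | (3E,5S)-3,5-dimethylhept-3-en-1-yne | CC[C@H](C)/C=C(C)/C#C | intermediate
23 | 2-[(1E,3E,5S)-3,5-dimethylhepta-1,3-dien-1-yl]-1,3,2-benzodioxaborole | CC[C@H](C)/C=C(C)/C=C/B1Oc2ccccc2O1 | intermediate
24 | [(1E,3E,5S)-3,5-dimethylhepta-1,3-dien-1-yl]boronic acid | CC[C@H](C)/C=C(C)/C=C/B(O)O | intermediate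
25 | (7R)-6-[(tert-butyldimethylsilyl)oxy]-3-[(1E,3E,5S)-3,5-dimethylhepta-1,3-dien-1-yl]-7-methyl-8-oxo-7,8-dihydroisoquinolin-7-yl acetate | CC[C@H](C)/C=C(C)/C=C/c1cc2C=C(O[Si](C)(C)C(C)(C)C)[C@@](C)(OC(C)=O)C(=O)c2cn1 | intermediate
26 | 1,4-diiodobutane | ICCCCI | starting material
27 | 2,2'-(butane-1,4-diyl)bis-isoquinolinium diiodide of 25 (both silyl enol ethers intact) | CC[C@H](C)/C=C(C)/C=C/c1cc2C=C(O[Si](C)(C)C(C)(C)C)[C@@](C)(OC(C)=O)C(=O)c2c[n+]1CCCC[n+]1cc2C(=O)[C@](C)(OC(C)=O)C(O[Si](C)(C)C(C)(C)C)=Cc2cc1/C=C/C(C)=C/[C@@H](C)CC.[I-].[I-] | intermediate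
28 | (7R,7'R)-2,2'-(butane-1,4-diyl)bis{3-[(1E,3E,5S)-3,5-dimethylhepta-1,3-dien-1-yl]-7-methyl-6,8-dioxo-2,6,7,8-tetrahydroisoquinolin-7-yl} diacetate (5,5'-dideschloro compound) | CC[C@H](C)/C=C(C)/C=C/C1=CC2=CC(=O)[C@@](C)(OC(C)=O)C(=O)C2=CN1CCCCN1C=C2C(=O)[C@](C)(OC(C)=O)C(=O)C=C2C=C1/C=C/C(C)=C/[C@@H](C)CC | intermediate
29 | penazaphilone I: (7S,7'S)-2,2'-(butane-1,4-diyl)bis{5-chloro-3-[(1E,3E,5S)-3,5-dimethylhepta-1,3-dien-1-yl]-7-methyl-6,8-dioxo-2,6,7,8-tetrahydroisoquinolin-7-yl} diacetate | CC[C@H](C)/C=C(C)/C=C/C1=CC2=C(Cl)C(=O)[C@@](C)(OC(C)=O)C(=O)C2=CN1CCCCN1C=C2C(=O)[C@](C)(OC(C)=O)C(=O)C(Cl)=C2C=C1/C=C/C(C)=C/[C@@H](C)CC | target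

**Step count and risks**

Total steps: 16. Longest linear sequence: 11 steps (1 → 2 → 7 → 9 → 10 → 13 → 14 → 16 → 17 → 25 → 28 → 29); the dioxolanone (1 step) and the dienylboronic acid (4 steps) are side branches.

Step 3. The lithium enolate may add to the electron-poor C5 of the triazine ring (σ-adduct formation) or fragment before it is acylated, so that little C-acylation takes place. The fallback avoids a free carbanion. It sets out from 2 and from enolate 6 and returns at 7. Ester 2 is saponified (LiOH, THF/H2O, 0 °C) to 3-(methylsulfanyl)-1,2,4-triazine-6-carboxylic acid F1, which is converted with oxalyl chloride and catalytic DMF into 3-(methylsulfanyl)-1,2,4-triazine-6-carbonyl chloride F2. Enolate 6 is trapped with TMSCl at −78 °C as (2R)-2-tert-butyl-5-methyl-4-[(trimethylsilyl)oxy]-1,3-dioxole F3. Mukaiyama-type C-acylation of the neutral silyl ketene acetal F3 by F2 in CH2Cl2 (−78 → 0 °C) should then give 7 with the same facial control by the tert-butyl group.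

Step 4. The thiolate may attack the triazinyl ketone so that retro-Claisen cleavage competes with lactone opening, or the freed tertiary alkoxide may undergo an acyloin-type shift before it is acetylated. The fallback builds the thioester without any ring opening. It sets out from acid F1 (made from 2 as in the fallback to step 3) and returns at 9. F1 is activated with carbonyldiimidazole to 6-(1H-imidazole-1-carbonyl)-3-(methylsulfanyl)-1,2,4-triazine F4. Magnesium-mediated decarboxylative Claisen condensation (Masamune type; MgCl2, Et3N) with 2-methylmalonic acid mono-S-methyl thioester should give racemic S-methyl 2-methyl-3-[3-(methylsulfanyl)-1,2,4-triazin-6-yl]-3-oxopropanethioate F5. Catalytic enantioselective α-hydroxylation (cinchona alkaloid catalyst of the appropriate pseudo-enantiomeric series, cumene hydroperoxide) should then set C7 in S-methyl (2S)-2-hydroxy-2-methyl-3-[3-(methylsulfanyl)-1,2,4-triazin-6-yl]-3-oxopropanethioate F6, and Ac2O/DMAP gives 9. Here the configuration rests on catalyst control instead of the lactate template.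

Step 8. Prototropic isomerisation of the propargyl ketone to the allenyl ketone, or thermal breakdown of the acetoxy diketone, may outrun the cycloaddition. The fallback keeps the same two bond formations and ring closures but runs them one oxidation level lower at C6. It sets out from 13 and returns at 16. Alcohol 13 is silylated (TBSOTf, 2,6-lutidine) to (2R,3RS)-3-[(tert-butyldimethylsilyl)oxy]-2-methyl-1-[3-(methylsulfanyl)-1,2,4-triazin-6-yl]-1-oxohex-5-yn-2-yl acetate F7, which has no acidic propargylic ketone position. Heating (o-dichlorobenzene, 150 °C) should give (7R)-6-[(tert-butyldimethylsilyl)oxy]-7-methyl-3-(methylsulfanyl)-8-oxo-5,6,7,8-tetrahydroisoquinolin-7-yl acetate F8. Acidic desilylation (HF·pyridine, to suppress acetyl migration) gives (7R)-6-hydroxy-7-methyl-3-(methylsulfanyl)-8-oxo-5,6,7,8-tetrahydroisoquinolin-7-yl acetate F9, and immediate Dess–Martin oxidation gives 16.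

Further compounds
F1 | step 3 | 3-(methylsulfanyl)-1,2,4-triazine-6-carboxylic acid | CSc1ncc(nn1)C(=O)O
F2 | step 3 | 3-(methylsulfanyl)-1,2,4-triazine-6-carbonyl chloride | CSc1ncc(nn1)C(=O)Cl
F3 | step 3 | (2R)-2-tert-butyl-5-methyl-4-[(trimethylsilyl)oxy]-1,3-dioxole | CC1=C(O[Si](C)(C)C)O[C@H](C(C)(C)C)O1
F4 | step 4 | 6-(1H-imidazole-1-carbonyl)-3-(methylsulfanyl)-1,2,4-triazine | CSc1ncc(nn1)C(=O)n1ccnc1
F5 | step 4 | S-methyl 2-methyl-3-[3-(methylsulfanyl)-1,2,4-triazin-6-yl]-3-oxopropanethioate (racemic) | CSc1ncc(nn1)C(=O)C(C)C(=O)SC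
F6 | step 4 | S-methyl (2S)-2-hydroxy-2-methyl-3-[3-(methylsulfanyl)-1,2,4-triazin-6-yl]-3-oxopropanethioate | CSc1ncc(nn1)C(=O)[C@](C)(O)C(=O)SC
F7 | step 8 | (2R,3RS)-3-[(tert-butyldimethylsilyl)oxy]-2-methyl-1-[3-(methylsulfanyl)-1,2,4-triazin-6-yl]-1-oxohex-5-yn-2-yl acetate | CSc1ncc(nn1)C(=O)[C@](C)(OC(C)=O)C(CC#C)O[Si](C)(C)C(C)(C)C
F8 | step 8 | (7R)-6-[(tert-butyldimethylsilyl)oxy]-7-methyl-3-(methylsulfanyl)-8-oxo-5,6,7,8-tetrahydroisoquinolin-7-yl acetate (both C6 epimers) | CSc1cc2CC(O[Si](C)(C)C(C)(C)C)[C@@](C)(OC(C)=O)C(=O)c2cn1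
F9 | step 8 | (7R)-6-hydroxy-7-methyl-3-(methylsulfanyl)-8-oxo-5,6,7,8-tetrahydroisoquinolin-7-yl acetate (both C6 epimers) | CSc1cc2CC(O)[C@@](C)(OC(C)=O)C(=O)c2cn1
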